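**Retrosynthetic overview**
1. Ptilosarcone 28 comes from C6 alcohol 27 by invertive chlorination; 8‑OH and 17‑H come from butenolide 23 by C6‑hydroxyl‑directed epoxidation and SmI2 opening.
2. The ten‑membered ring (3Z‑alkene, C2–O, C5=CH2) comes from 2,5‑furanophane 18: NBS/H2O opens the furan to the Z‑ene‑1,4‑dione, then C5 methylenation and C2 reduction.
3. Furanophane 18 comes from NiCl2/CrCl2 ring closure at C8–C9 and a vinylogous aldol at C6–C7 with bromobutenolide 13 (lactone ring preformed).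
4. Ring A comes from prochiral dienone 3: Rh‑catalysed vinyl addition desymmetrises it (C10, C1), followed by C11 methylation and C14 borylation/oxidation.
5. Dienone 3 comes from the dearomatising oxidative para C–C coupling of p‑cresol with furan. Ring order: ring A, then lactone, then ten‑membered ring.

Assumption: locants C1–C20 follow briarane numbering (C15 on C1, C16 on C5, C18 on C17, C19 the lactone carbonyl, C20 on C11); 3‑methyltetronic acid is taken as commercial; catalyst and ligand antipodes are those that give the configurations drawn. The route is a paper proposal; stereochemical outcomes are predictions.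

**Step 1**
Reactants: 1 p‑cresol; 2 furan
Product: 3 4‑(furan‑2‑yl)‑4‑methylcyclohexa‑2,5‑dien‑1‑one
Conditions: PhI(OAc)2 (1.1 equiv), furan (10 equiv), (CF3)2CHOH, −20 to 0 °C
Reagents that add atoms: none
Why: Proposed new method: PhI(OAc)2 in hexafluoroisopropanol converts the phenol into a phenoxenium‑type cation that furan captures at the para carbon through its C2 (loss of H+ then restores the furan), the closest known reactions being the oxidative para‑allylation of 4‑alkylphenols with allylsilanes and oxidative phenol–furan/thiophene couplings with the same reagent; furan is about as nucleophilic as allyltrimethylsilane, its excess suppresses double coupling, and the product is achiral.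

**Step 2**
Reactants: 3 4‑(furan‑2‑yl)‑4‑methylcyclohexa‑2,5‑dien‑1‑one
Product: 4 (4S,5R)‑4‑(furan‑2‑yl)‑4‑methyl‑5‑vinylcyclohex‑2‑en‑1‑one
Conditions: [Rh(C2H4)2Cl]2 (2.5 mol %), (R,R)‑2,5‑diphenylbicyclo[2.2.2]octa‑2,5‑diene (5.5 mol %), CH2=CHBF3K (1.5 equiv), Et3N, dioxane/H2O 10:1, 40 °C
Reagents that add atoms: potassium vinyltrifluoroborate [K+].C=C[B-](F)(F)F
Why: Rhodium‑catalysed asymmetric conjugate addition (Hayashi–Miyaura type) desymmetrises the dienone; the chiral diene selects one enantiotopic enone and the vinyl group enters anti to the larger 2‑furyl group, which fixes C10 and with it the quaternary C1.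

**Step 3**
Reactants: 4 (4S,5R)‑4‑(furan‑2‑yl)‑4‑methyl‑5‑vinylcyclohex‑2‑en‑1‑one
Product: 6 (4S,5S,6R)‑4‑(furan‑2‑yl)‑4,6‑dimethyl‑5‑vinylcyclohex‑2‑en‑1‑one, via C11‑epimeric methyl ketone 5 (not isolated)
Conditions: LiN(iPr)2 (1.05 equiv), THF, −78 °C; MeI (1.0 equiv), −78 to −40 °C; then LiN(iPr)2 (1.3 equiv), −78 °C; AcOH in THF, −78 °C
Reagents that add atoms: iodomethane CI
Why: Kinetic α'‑enolate methylation occurs anti to the vinyl group (giving 5), and re‑enolisation followed by kinetic protonation from the face opposite the pseudoaxial C10 vinyl group turns the C11 methyl cis to vinyl (11R of the target).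

**Step 4**
Reactants: 6 (4S,5S,6R)‑4‑(furan‑2‑yl)‑4,6‑dimethyl‑5‑vinylcyclohex‑2‑en‑1‑one
Product: 8 (2R,3S,4R,5S)‑4‑(furan‑2‑yl)‑5‑hydroxy‑2,4‑dimethyl‑3‑vinylcyclohexan‑1‑one, via C14 pinacol boronate 7 (not isolated)
Conditions: CuCl (5 mol %), NaOtBu (7 mol %), (R)‑DTBM‑Segphos (5.5 mol %), B2pin2 (1.1 equiv), MeOH (2 equiv), THF, rt; then NaBO3·4H2O, THF/H2O, rt
Reagents that add atoms: bis(pinacolato)diboron CC1(C)OB(OC1(C)C)B1OC(C)(C)C(C)(C)O1; sodium perborate [Na+].[O-]OB=O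
Why: Copper‑catalysed conjugate borylation of the remaining enone, with a chiral ligand matched to the substrate, puts boron on C14 anti to the C10 vinyl group, and perborate oxidation with retention gives the 14S alcohol.

**Step 5**
Reactants: 8 (2R,3S,4R,5S)‑4‑(furan‑2‑yl)‑5‑hydroxy‑2,4‑dimethyl‑3‑vinylcyclohexan‑1‑one
Product: 9 (6R,7S,8R,9S)‑8‑(furan‑2‑yl)‑6,8‑dimethyl‑7‑vinyl‑1,4‑dioxaspiro[4.5]decan‑9‑ol
Conditions: TMSOCH2CH2OTMS (1.5 equiv), TMSOTf (5 mol %), CH2Cl2, −78 to −20 °C; pyridine then aq. NaHCO3; brief K2CO3/MeOH, 0 °C, to cleave any O‑SiMe3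
Reagents that add atoms: 1,2‑bis(trimethylsilyloxy)ethane C[Si](C)(C)OCCO[Si](C)(C)C
Why: Noyori ketalisation (aprotic, low temperature) masks the C12 ketone without dehydrating the β‑hydroxy ketone; no stereocentre is touched.

**Step 6**
Reactants: 9 (6R,7S,8R,9S)‑8‑(furan‑2‑yl)‑6,8‑dimethyl‑7‑vinyl‑1,4‑dioxaspiro[4.5]decan‑9‑ol
Product: 10 5‑[(6R,7S,8R,9S)‑9‑hydroxy‑6,8‑dimethyl‑7‑vinyl‑1,4‑dioxaspiro[4.5]decan‑8‑yl]furan‑2‑carbaldehyde
Conditions: n‑BuLi (2.3 equiv), THF, −78 to 0 °C; DMF (3 equiv), 0 °C; H2O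
Reagents that add atoms: N,N‑dimethylformamide CN(C)C=O
Why: α‑Lithiation of the 2‑alkylfuran at its free C5 position (alkoxide, ketal and vinyl group are inert) and formylation with DMF introduces C6 as an aldehyde.

**Step 7**
Reactants: 10 5‑[(6R,7S,8R,9S)‑9‑hydroxy‑6,8‑dimethyl‑7‑vinyl‑1,4‑dioxaspiro[4.5]decan‑8‑yl]furan‑2‑carbaldehyde
Product: 11 (6R,7S,8R,9S)‑8‑(5‑formylfuran‑2‑yl)‑6,8‑dimethyl‑7‑vinyl‑1,4‑dioxaspiro[4.5]decan‑9‑yl butanoate
Conditions: (n‑PrCO)2O (1.5 equiv), Et3N, DMAP (0.1 equiv), CH2Cl2, 0 °C to rt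
Reagents that add atoms: butyric anhydride CCCC(=O)OC(=O)CCC
Why: DMAP‑catalysed acylation installs the final C14 butanoate while C12 is a ketal, so the ester is not β to a free ketone and cannot eliminate.

**Step 8**
Reactants: 12 3‑methyltetronic acid [4‑hydroxy‑3‑methylfuran‑2(5H)‑one]
Product: 13 4‑bromo‑3‑methylfuran‑2(5H)‑one
Conditions: (COBr)2 (1.3 equiv), DMF (cat.), CH2Cl2, 0 °C to rt
Reagents that add atoms: oxalyl bromide O=C(Br)C(=O)Br
Why: Vilsmeier‑type bromodehydroxylation of the tetronic acid enol gives the β‑bromobutenolide that carries C7, C8, C17, C18 and C19.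

**Step 9**
Reactants: 11 (6R,7S,8R,9S)‑8‑(5‑formylfuran‑2‑yl)‑6,8‑dimethyl‑7‑vinyl‑1,4‑dioxaspiro[4.5]decan‑9‑yl butanoate; 13 4‑bromo‑3‑methylfuran‑2(5H)‑one
Product: 15 silyl ether of the vinylogous aldol adduct: 11 in which CHO has become C6H(OTBS) (6S) bonded to C7 (2S) of a 3‑bromo‑4‑methyl‑5‑oxo‑2,5‑dihydrofuran‑2‑yl ring, via free C6 alcohol 14 (not isolated)
Conditions: 13 (1.5 equiv), axially chiral binaphthyl guanidine base (5 mol %), THF, −40 °C; then TBSOTf (1.5 equiv), 2,6‑lutidine (2.5 equiv), −40 to 0 °C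
Reagents that add atoms: tert‑butyldimethylsilyl triflate CC(C)(C)[Si](C)(C)OS(=O)(=O)C(F)(F)F
Why: Catalytic direct vinylogous aldol addition of the butenolide γ‑carbon (C7) to the furan aldehyde gives the syn C6/C7 adduct under catalyst control (the ring A stereocentres are remote), and in situ silylation protects O6.

**Step 10**
Reactants: 15 silyl ether of the vinylogous aldol adduct
Product: 16 C9 aldehyde: 15 with the vinyl group on C10 cut down to CHO
Conditions: OsO4 (2 mol %), NaIO4 (4 equiv), 2,6‑lutidine (2 equiv), dioxane/H2O 3:1, rt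
Reagents that add atoms: osmium tetroxide O=[Os](=O)(=O)=O; sodium periodate [Na+].[O-][I](=O)(=O)=O
Why: Lemieux–Johnson cleavage attacks only the monosubstituted alkene (the bromobutenolide is electron‑poor, the furan aromatic) and leaves the configuration at C10 unchanged.

**Step 11**
Reactants: 16 C9 aldehyde
Product: 17 furanophane alcohol (C2–C5 = furan ring carbons bridged by O; 12‑ethylene ketal; 14S‑butanoate; 6‑OTBS; 7R‑8(17)‑en‑19,7‑olide; free 9S‑OH)
Conditions: CrCl2 (8 equiv), NiCl2 (0.2 equiv), DMSO/THF 3:1, 25 °C, slow addition to 2 mM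
Reagents that add atoms: none
Why: Intramolecular Nozaki–Hiyama–Kishi coupling of the β‑bromobutenolide with the C9 aldehyde closes the ten‑membered carbocycle as a [6](2,5)furanophane, a ring type this reaction is known to close; the macrocyclic transition state is expected to give 9S (a chiral sulfonamide ligand on chromium can reinforce it).

**Step 12**
Reactants: 17 furanophane alcohol
Product: 18 9‑acetate of 17
Conditions: Ac2O, Et3N, DMAP (cat.), CH2Cl2, 0 °C to rt
Reagents that add atoms: acetic anhydride CC(=O)OC(C)=O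
Why: Standard DMAP‑catalysed acetylation of the only free hydroxyl; the conditions are too weakly basic to deprotonate the butenolide γ‑position.

**Step 13**
Reactants: 18 9‑acetate of 17
Product: 19 Z‑ene‑2,5‑dione (furan opened; C2=O and C5=O; 3Z alkene; other groups as in 18)
Conditions: NBS (1.05 equiv), NaHCO3 (2 equiv), acetone/H2O 10:1, −20 °C
Reagents that add atoms: water O
Why: Oxidative dearomatisation of the 2,5‑dialkylfuran (bromination, water capture, loss of HBr) opens it to the cis‑ene‑1,4‑dione, so the Z geometry of C3=C4 is inherited from the ring and the carbocycle is revealed as a plain ten‑membered ring.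

**Step 14**
Reactants: 19 Z‑ene‑2,5‑dione
Product: 20 5(16)‑methylene 2‑ketone (as 19 with C5=CH2)
Conditions: Cp2Ti(μ‑CH2)(μ‑Cl)AlMe2 (Tebbe reagent, 1.3 equiv), pyridine (cat.), THF/toluene, −40 to 0 °C
Reagents that add atoms: Tebbe reagent C[Al-]1(C)C[Ti](C2C=CC=C2)(C2C=CC=C2)[Cl+]1
Why: Tebbe methylenation (carbonyl olefination through an oxatitanacyclobutane) is non‑basic, so the butenolide γ‑proton and the β‑silyloxy group survive, and it takes the C5 ketone in preference to the C2 ketone shielded by quaternary C1, the esters and the lactone.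

**Step 15**
Reactants: 20 5(16)‑methylene 2‑ketone
Product: 21 2S allylic alcohol (as 20 with C2–OH)
Conditions: NaBH4 (1.5 equiv), CeCl3·7H2O (1.5 equiv), MeOH, −78 °C
Reagents that add atoms: none
Why: Luche 1,2‑reduction of the dienone; hydride is delivered to the outer face of the C2 carbonyl anti to the C15 methyl group, which corresponds to 2S.

**Step 16**
Reactants: 21 2S allylic alcohol
Product: 22 2,9‑diacetate (as 21 with C2–OAc)
Conditions: Ac2O, Et3N, DMAP (cat.), CH2Cl2, 0 °C to rt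
Reagents that add atoms: acetic anhydride CC(=O)OC(C)=O
Why: Acetylation of the single free secondary hydroxyl under the same mild conditions as step 12.

**Step 17**
Reactants: 22 2,9‑diacetate
Product: 23 6‑alcohol (as 22 with free C6–OH; hydroxyl opposite in space to the Cl of 28)
Conditions: HF·pyridine, pyridine, THF, 0 °C to rt
Reagents that add atoms: none
Why: Buffered fluoride cleaves only the silyl ether; ketal, esters and the dienyl acetate are stable.

**Step 18**
Reactants: 23 6‑alcohol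
Product: 24 8,17‑epoxide of 23 (epoxide oxygen on the C6 side of the lactone ring; 8R)
Conditions: t‑BuOOH (3 equiv), n‑BuLi (2.9 equiv), THF, −78 to −20 °C; H2O
Reagents that add atoms: tert‑butyl hydroperoxide CC(C)(C)OO
Why: Proposed new method: Weitz–Scheffer nucleophilic epoxidation of the butenolide in which lithium tert‑butyl peroxide is held by the homoallylic C6 hydroxyl and so attacks C8 on the face syn to C6 (the face an undirected reagent avoids), the enolate then closing the epoxide irreversibly; the closest known reactions are lithium‑alkoxide‑directed nucleophilic epoxidations of γ‑hydroxy enones and vinyl sulfones and peroxide epoxidations of tetrasubstituted enones and butenolides.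

**Step 19**
Reactants: 24 8,17‑epoxide of 23
Product: 26 8R‑hydroxy‑17R lactone (as 23 with saturated lactone; 8‑OH; 17‑H), via C17‑epimeric hydroxy lactone 25 (not isolated)
Conditions: SmI2 (2.5 equiv), THF/MeOH, −78 °C; then DBU (1 equiv), toluene, 50 °C on the crude product
Reagents that add atoms: none
Why: SmI2 cleaves the C17–O bond of the α,β‑epoxy lactone (β‑hydroxy ester formation) and leaves the 8‑OH; DBU then equilibrates the epimerisable C17 to the more stable 17R isomer (methyl trans to the bulky C9).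

**Step 20**
Reactants: 26 8R‑hydroxy‑17R lactone
Product: 27 12‑ketone: 6‑dechloro‑6‑epi‑hydroxy‑ptilosarcone
Conditions: PPTS (0.3 equiv), acetone/H2O 10:1, 45 °C
Reagents that add atoms: water O
Why: Mild acid‑catalysed ketal exchange frees the C12 ketone; the β‑butanoyloxy ketone tolerates acid and the allylic C6–OH is deactivated towards ionisation by the acyloxy‑bearing C7.

**Step 21**
Reactants: 27 12‑ketone
Product: 28 ptilosarcone
Conditions: PPh3 (1.5 equiv), hexachloroacetone (3 equiv), CH2Cl2, −20 to 0 °C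
Reagents that add atoms: hexachloroacetone ClC(Cl)(Cl)C(=O)C(Cl)(Cl)Cl
Why: Triphenylphosphine–hexachloroacetone converts secondary allylic alcohols into chlorides by SN2 with inversion and without allylic transposition under neutral conditions; the tertiary 8‑OH is inert and inversion gives 6S.

**Compound list**
1 | p‑cresol (4‑methylphenol) | Cc1ccc(O)cc1 | starting material
2 | furan | c1ccoc1 | starting material
3 | 4‑(furan‑2‑yl)‑4‑methylcyclohexa‑2,5‑dien‑1‑one | CC1(C=CC(=O)C=C1)c1ccco1 | intermediate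
4 | (4S,5R)‑4‑(furan‑2‑yl)‑4‑methyl‑5‑vinylcyclohex‑2‑en‑1‑one | C=C[C@H]1CC(=O)C=C[C@]1(C)c1ccco1 | intermediate
5 | (4S,5S,6S)‑4‑(furan‑2‑yl)‑4,6‑dimethyl‑5‑vinylcyclohex‑2‑en‑1‑one (C11 epimer of 6) | C=C[C@H]1[C@H](C)C(=O)C=C[C@]1(C)c1ccco1 | intermediate
6 | (4S,5S,6R)‑4‑(furan‑2‑yl)‑4,6‑dimethyl‑5‑vinylcyclohex‑2‑en‑1‑one | C=C[C@H]1[C@@H](C)C(=O)C=C[C@]1(C)c1ccco1 | intermediate
7 | C14 pinacol boronate of 6 (boron trans to vinyl) | C=C[C@H]1[C@@H](C)C(=O)C[C@H](B2OC(C)(C)C(C)(C)O2)[C@]1(C)c1ccco1 | intermediate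
8 | (2R,3S,4R,5S)‑4‑(furan‑2‑yl)‑5‑hydroxy‑2,4‑dimethyl‑3‑vinylcyclohexan‑1‑one | C=C[C@H]1[C@@H](C)C(=O)C[C@H](O)[C@]1(C)c1ccco1 | intermediate
9 | (6R,7S,8R,9S)‑8‑(furan‑2‑yl)‑6,8‑dimethyl‑7‑vinyl‑1,4‑dioxaspiro[4.5]decan‑9‑ol | C=C[C@H]1[C@@H](C)C2(OCCO2)C[C@H](O)[C@]1(C)c1ccco1 | intermediate
10 | 5‑[(6R,7S,8R,9S)‑9‑hydroxy‑6,8‑dimethyl‑7‑vinyl‑1,4‑dioxaspiro[4.5]decan‑8‑yl]furan‑2‑carbaldehyde | C=C[C@H]1[C@@H](C)C2(OCCO2)C[C@H](O)[C@]1(C)c1ccc(C=O)o1 | intermediate
11 | (6R,7S,8R,9S)‑8‑(5‑formylfuran‑2‑yl)‑6,8‑dimethyl‑7‑vinyl‑1,4‑dioxaspiro[4.5]decan‑9‑yl butanoate | C=C[C@H]1[C@@H](C)C2(OCCO2)C[C@H](OC(=O)CCC)[C@]1(C)c1ccc(C=O)o1 | intermediate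
12 | 3‑methyltetronic acid [4‑hydroxy‑3‑methylfuran‑2(5H)‑one] | CC1=C(O)COC1=O | starting material
13 | 4‑bromo‑3‑methylfuran‑2(5H)‑one | CC1=C(Br)COC1=O | intermediate
14 | vinylogous aldol adduct: 11 with CHO turned into C6H(OH) (6S) bonded to C7 (2S) of a 3‑bromo‑4‑methyl‑5‑oxo‑2,5‑dihydrofuran‑2‑yl ring | C=C[C@H]1[C@@H](C)C2(OCCO2)C[C@H](OC(=O)CCC)[C@]1(C)c1ccc(o1)[C@@H](O)[C@@H]1OC(=O)C(C)=C1Br | intermediate
15 | tert‑butyldimethylsilyl ether of 14 | C=C[C@H]1[C@@H](C)C2(OCCO2)C[C@H](OC(=O)CCC)[C@]1(C)c1ccc(o1)[C@@H](O[Si](C)(C)C(C)(C)C)[C@@H]1OC(=O)C(C)=C1Br | intermediate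
16 | C9 aldehyde (15 with vinyl cut down to CHO on C10) | O=C[C@H]1[C@@H](C)C2(OCCO2)C[C@H](OC(=O)CCC)[C@]1(C)c1ccc(o1)[C@@H](O[Si](C)(C)C(C)(C)C)[C@@H]1OC(=O)C(C)=C1Br | intermediate
17 | furanophane alcohol (C2–C5 = furan carbons; 12‑ethylene ketal; 14S‑butanoate; 6‑OTBS; 7R‑8(17)‑en‑19,7‑olide; 9S‑OH) | O[C@H]1[C@H]2[C@@H](C)C3(OCCO3)C[C@H](OC(=O)CCC)[C@]2(C)c2ccc(o2)[C@@H](O[Si](C)(C)C(C)(C)C)[C@@H]2OC(=O)C(C)=C12 | intermediate
18 | 9‑acetate of 17 | CC(=O)O[C@H]1[C@H]2[C@@H](C)C3(OCCO3)C[C@H](OC(=O)CCC)[C@]2(C)c2ccc(o2)[C@@H](O[Si](C)(C)C(C)(C)C)[C@@H]2OC(=O)C(C)=C12 | intermediate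
19 | Z‑ene‑2,5‑dione (furan of 18 opened; C2=O, C5=O, 3Z) | CC(=O)O[C@H]1[C@H]2[C@@H](C)C3(OCCO3)C[C@H](OC(=O)CCC)[C@]2(C)C(=O)/C=C\C(=O)[C@@H](O[Si](C)(C)C(C)(C)C)[C@@H]2OC(=O)C(C)=C12 | intermediate
20 | 5(16)‑methylene 2‑ketone | CC(=O)O[C@H]1[C@H]2[C@@H](C)C3(OCCO3)C[C@H](OC(=O)CCC)[C@]2(C)C(=O)/C=C\C(=C)[C@@H](O[Si](C)(C)C(C)(C)C)[C@@H]2OC(=O)C(C)=C12 | intermediate
21 | 2S allylic alcohol | CC(=O)O[C@H]1[C@H]2[C@@H](C)C3(OCCO3)C[C@H](OC(=O)CCC)[C@]2(C)[C@@H](O)/C=C\C(=C)[C@@H](O[Si](C)(C)C(C)(C)C)[C@@H]2OC(=O)C(C)=C12 | intermediate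
22 | 2,9‑diacetate | CC(=O)O[C@H]1[C@H]2[C@@H](C)C3(OCCO3)C[C@H](OC(=O)CCC)[C@]2(C)[C@@H](OC(C)=O)/C=C\C(=C)[C@@H](O[Si](C)(C)C(C)(C)C)[C@@H]2OC(=O)C(C)=C12 | intermediate
23 | 6‑alcohol (free C6–OH, opposite in space to the Cl of 28; butenolide intact) | CC(=O)O[C@H]1[C@H]2[C@@H](C)C3(OCCO3)C[C@H](OC(=O)CCC)[C@]2(C)[C@@H](OC(C)=O)/C=C\C(=C)[C@@H](O)[C@@H]2OC(=O)C(C)=C12 | intermediate
24 | 8,17‑epoxide of 23 (oxygen on the C6 side of the lactone) | CC(=O)O[C@H]1[C@H]2[C@@H](C)C3(OCCO3)C[C@H](OC(=O)CCC)[C@]2(C)[C@@H](OC(C)=O)/C=C\C(=C)[C@@H](O)[C@@H]2OC(=O)[C@]3(C)O[C@]123 | intermediate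
25 | C17 epimer of 26 | CC(=O)O[C@H]1[C@H]2[C@@H](C)C3(OCCO3)C[C@H](OC(=O)CCC)[C@]2(C)[C@@H](OC(C)=O)/C=C\C(=C)[C@@H](O)[C@@H]2OC(=O)[C@@H](C)[C@@]12O | intermediate
26 | 8R‑hydroxy‑17R lactone (12‑ketal; 6‑OH) | CC(=O)O[C@H]1[C@H]2[C@@H](C)C3(OCCO3)C[C@H](OC(=O)CCC)[C@]2(C)[C@@H](OC(C)=O)/C=C\C(=C)[C@@H](O)[C@@H]2OC(=O)[C@H](C)[C@@]12O | intermediate
27 | 12‑ketone: 6‑dechloro‑6‑epi‑hydroxy‑ptilosarcone | CC(=O)O[C@H]1[C@H]2[C@@H](C)C(=O)C[C@H](OC(=O)CCC)[C@]2(C)[C@@H](OC(C)=O)/C=C\C(=C)[C@@H](O)[C@@H]2OC(=O)[C@H](C)[C@@]12O | intermediate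
28 | ptilosarcone (1R,2S,6S,7R,8R,9S,10S,11R,14S,17R; 3Z) | CC(=O)O[C@H]1[C@H]2[C@@H](C)C(=O)C[C@H](OC(=O)CCC)[C@]2(C)[C@@H](OC(C)=O)/C=C\C(=C)[C@H](Cl)[C@@H]2OC(=O)[C@H](C)[C@@]12O | target

**Step count and risks**
Total: 21 steps. Longest linear sequence: 20 steps (steps 1–7 and 9–21, from p‑cresol).

Most likely to fail, first: step 1. The oxidative para‑furylation has no direct precedent and may give ortho coupling, [3+2] adducts or furan oxidation instead. The fallback sets out from furan 2 and comes back at dienone 3. Acetylation of 2 (Ac2O, H3PO4) gives 2‑acetylfuran F1; Wittig reaction with Ph3P=CHOMe gives the enol ether 2‑(1‑methoxyprop‑1‑en‑2‑yl)furan F2; mild aqueous acid gives 2‑(furan‑2‑yl)propanal F3; Robinson annulation with methyl vinyl ketone (pyrrolidine, then AcOH/NaOAc) gives 4‑(furan‑2‑yl)‑4‑methylcyclohex‑2‑en‑1‑one F4; dehydrogenation with 2‑iodoxybenzoic acid in DMSO at 65 °C gives 3.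

Second: step 11. The trans‑fused furanophane may be too strained to close at C8–C9, and the C9 configuration rests on the macrocyclic transition state (a simple Felkin analysis of the open‑chain aldehyde points to the C9 epimer). The fallback sets out from ketal alcohol 9 and comes back at acetate 18, closing the ring at C6–C7 instead. Butanoylation of 9 gives the furan butanoate F5; Lemieux–Johnson cleavage gives the C9 aldehyde F6; intermolecular NiCl2/CrCl2 coupling with 13 under a chiral sulfonamide ligand gives the 9S alcohol F7; acetylation gives the acetate F8; Vilsmeier formylation (POCl3, DMF, 0 °C) of the furan gives the furan aldehyde F9; an intramolecular direct vinylogous aldol under the guanidine catalyst at high dilution, with TBSOTf/2,6‑lutidine added in the same flask, gives 18.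

Third: step 18. The tetrasubstituted butenolide may resist peroxide addition, or the hydroxyl may fail to steer it to the C6 face. The fallback sets out from 23 and comes back at 26 by a tethered oxa‑Michael addition. Benzaldehyde and catalytic KOtBu form the C6 hemiacetal alkoxide, which adds to C8 within a six‑membered ring (necessarily on the C6 face) and, after protonation and equilibration at C17, gives the 6,8‑O‑benzylidene acetal F10; PPTS in wet methanol removes the acetal to give 26.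

**Further compounds**
F1 | step 1 | 2‑acetylfuran | CC(=O)c1ccco1
F2 | step 1 | 2‑(1‑methoxyprop‑1‑en‑2‑yl)furan | COC=C(C)c1ccco1
F3 | step 1 | 2‑(furan‑2‑yl)propanal | CC(C=O)c1ccco1
F4 | step 1 | 4‑(furan‑2‑yl)‑4‑methylcyclohex‑2‑en‑1‑one | CC1(CCC(=O)C=C1)c1ccco1
F5 | step 11 | butanoate of 9 | C=C[C@H]1[C@@H](C)C2(OCCO2)C[C@H](OC(=O)CCC)[C@]1(C)c1ccco1
F6 | step 11 | C9 aldehyde from F5 | O=C[C@H]1[C@@H](C)C2(OCCO2)C[C@H](OC(=O)CCC)[C@]1(C)c1ccco1
F7 | step 11 | 9S alcohol bearing the 3‑methylbutenolide at C8 | O[C@H](C1=C(C)C(=O)OC1)[C@H]1[C@@H](C)C2(OCCO2)C[C@H](OC(=O)CCC)[C@]1(C)c1ccco1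
F8 | step 11 | 9‑acetate of F7 | CC(=O)O[C@H](C1=C(C)C(=O)OC1)[C@H]1[C@@H](C)C2(OCCO2)C[C@H](OC(=O)CCC)[C@]1(C)c1ccco1
F9 | step 11 | 5‑formylfuran derived from F8 | CC(=O)O[C@H](C1=C(C)C(=O)OC1)[C@H]1[C@@H](C)C2(OCCO2)C[C@H](OC(=O)CCC)[C@]1(C)c1ccc(C=O)o1
F10 | step 18 | 6,8‑O‑benzylidene acetal of 26 | CC(=O)O[C@H]1[C@H]2[C@@H](C)C3(OCCO3)C[C@H](OC(=O)CCC)[C@]2(C)[C@@H](OC(C)=O)/C=C\C(=C)[C@H]3OC(c4ccccc4)O[C@]14[C@@H](C)C(=O)O[C@@H]34
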